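Five neighbouring carbons of ring A are oxygenated: C5, C6, C7 and C8 carry OH or OMe, C8a carries the ring C oxygen, and the C5 and C8 oxygens are para. A squarate-derived 4-alkenylcyclobutenone rearranges on heating to exactly this array, so the route cuts ring A at C4a–C5. The precursor is a 2,3,4-trimethoxycyclobutenone whose C4 is bonded to C6 of an enantiopure (2S)-2-aryl-4-silyloxy-3,4-dihydro-2H-pyran. Thermolysis opens the four-membered ring to a dienylketene that closes onto pyran C5 and aromatises; one operation thus builds ring A on ring C with the C6, C7 and C8 methoxy groups in place and only the C5 hydroxyl free. C2 is set earlier by an asymmetric hetero-Diels–Alder reaction.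

Key step: step 6

Remarks on the chemistry:
- Flavanone numbering is used. Ring A is the benzo ring (C4a to C8a), ring C the pyranone (O1 to C4), ring B the aryl group on C2. The monocyclic pyrans are numbered O1, C2 (aryl), C3, C4 (oxygen), C5, C6.
- The carbinol oxygen of the squarate adduct is methylated in the flask in which it forms. The ring expansion then delivers C8 as its methyl ether and C5 as the only free phenol, and no air-sensitive free hydroquinone is handled.
- The C4 silyl group is triisopropylsilyl, which has no Si–CH3 protons that t-BuLi could remove.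
- Assumption for step 2: with (S)-BINOL and Ti(OiPr)4 the carbon nucleophile is taken to add to the Si face of the aldehyde, as such catalysts do in allylations and aldol-type additions of aromatic aldehydes. Should the dihydropyranone prove to be (R), (R)-BINOL is used instead.

Step 1
Reactants: 1 2-hydroxy-6-methoxybenzaldehyde
Product: 2 2-isopropoxy-6-methoxybenzaldehyde
Conditions: 2-bromopropane, K2CO3, DMF, 60 °C
Reagents that add atoms: 2-bromopropane, CC(C)Br
Why: Williamson etherification of the phenoxide formed with K2CO3 should proceed cleanly, and the isopropyl ether is chosen because it tolerates t-BuLi and heat yet is cleaved by BCl3 in the last step.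

Step 2
Reactants: 2 2-isopropoxy-6-methoxybenzaldehyde; 3 (E)-1-methoxy-3-(trimethylsilyloxy)buta-1,3-diene
Product: 5 (S)-2-(2-isopropoxy-6-methoxyphenyl)-2,3-dihydro-4H-pyran-4-one, via silylated aldol adduct 4 (not isolated)
Conditions: (S)-BINOL (20 mol%), Ti(OiPr)4 (10 mol%), 4 Å MS, Et2O, −20 °C; then CF3CO2H, CH2Cl2, 0 °C
Reagents that add atoms: none
Why: The Lewis acid formed from (S)-BINOL and Ti(OiPr)4 should promote a Mukaiyama aldol addition of the diene terminus to the aldehyde, CF3CO2H then closes the ring with loss of methanol (a formal hetero-Diels–Alder reaction), and C2 is set by catalyst control through addition to the Si face of the aldehyde.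

Step 3
Reactants: 5 (S)-2-(2-isopropoxy-6-methoxyphenyl)-2,3-dihydro-4H-pyran-4-one
Product: 6 (2S,4S)-2-(2-isopropoxy-6-methoxyphenyl)-3,4-dihydro-2H-pyran-4-ol (2,4-cis)
Conditions: NaBH4, CeCl3·7H2O, MeOH, −78 °C
Reagents that add atoms: none
Why: Luche reduction delivers hydride 1,2 to the enone carbonyl along the axial trajectory of the half-chair that holds the C2 aryl group equatorial, so the new C4 carbinol centre should form cis to the aryl group (4S) under substrate control.

Step 4
Reactants: 6 (2S,4S)-2-(2-isopropoxy-6-methoxyphenyl)-3,4-dihydro-2H-pyran-4-ol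
Product: 7 (2S,4S)-2-(2-isopropoxy-6-methoxyphenyl)-4-(triisopropylsilyloxy)-3,4-dihydro-2H-pyran
Conditions: TIPSOTf, 2,6-lutidine, CH2Cl2, −78 to 0 °C
Reagents that add atoms: triisopropylsilyl trifluoromethanesulfonate, CC(C)[Si](OS(=O)(=O)C(F)(F)F)(C(C)C)C(C)C
Why: Silylation of the secondary allylic alcohol with a silyl triflate and a hindered pyridine base is routine, and the triisopropylsilyl ether withstands t-BuLi and the later heating.

Step 5
Reactants: 7 (2S,4S)-2-(2-isopropoxy-6-methoxyphenyl)-4-(triisopropylsilyloxy)-3,4-dihydro-2H-pyran; 8 dimethyl squarate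
Product: 11 4-[(2S,4S)-2-(2-isopropoxy-6-methoxyphenyl)-4-(triisopropylsilyloxy)-3,4-dihydro-2H-pyran-6-yl]-2,3,4-trimethoxycyclobut-2-en-1-one (both epimers at cyclobutenone C4), via C6-lithiated dihydropyran 9 (not isolated), via lithium alkoxide 10 (not isolated)
Conditions: t-BuLi (1.6 equiv), THF, −78 to 0 °C; then cannulated into 8 (1.3 equiv), THF, −78 °C; then MeOTf, −78 to −20 °C
Reagents that add atoms: methyl trifluoromethanesulfonate, COS(=O)(=O)C(F)(F)F
Why: The vinylic C6–H next to the ring oxygen is the kinetically most acidic site (enol ether α-lithiation, as practised on glycals), the vinyllithium adds 1,2 to one carbonyl of the squarate at −78 °C, and the tertiary lithium alkoxide is O-methylated by MeOTf in the same flask; the new carbinol centre forms without control, which is immaterial because it becomes aromatic C8.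

Step 6
Reactants: 11 4-[(2S,4S)-2-(2-isopropoxy-6-methoxyphenyl)-4-(triisopropylsilyloxy)-3,4-dihydro-2H-pyran-6-yl]-2,3,4-trimethoxycyclobut-2-en-1-one
Product: 14 (2S,4S)-2-(2-isopropoxy-6-methoxyphenyl)-6,7,8-trimethoxy-4-(triisopropylsilyloxy)chroman-5-ol, via dienylketene 12 (not isolated), via cyclohexadienone 13 (not isolated)
Conditions: PhMe (degassed, 0.02 M), 110 °C
Reagents that add atoms: none
Why: Heating should trigger conrotatory 4π opening of the cyclobutenone C1–C4 bond to dienylketene 12, whose thermal disrotatory 6π electrocyclisation joins the ketene carbon (future C5) to the enol ether β-carbon (pyran C5, future C4a) and so closes the six-membered ring A as cyclohexadienone 13; enolisation of the C4a–H then gives phenol 14. The closest known reaction type is the Moore rearrangement of 4-alkenyl-4-hydroxy- or 4-alkoxycyclobutenones from squarate esters to hydroquinones and their monoethers, which also accepts cyclic enol ethers as the alkenyl group. No stereocentre is created, since the sp3 C4a of 13 is erased on aromatisation and the mixed configuration of the former carbinol carbon vanishes when it becomes aromatic C8. The step needs torquoselectivity and clean intramolecular capture of the ketene: the donor methoxy group on the breaking bond rotates outward, which turns the dihydropyranyl group inward (cis to the ketene), and the only π bond within reach is C5=C6 of the enol ether, so the new bond can form at C4a alone. Because the carbinol oxygen is already methylated, C8 emerges as OMe and C5 as the only free OH, and the neutral conditions should leave C2, C4 and the silyl ether untouched.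

Step 7
Reactants: 14 (2S,4S)-2-(2-isopropoxy-6-methoxyphenyl)-6,7,8-trimethoxy-4-(triisopropylsilyloxy)chroman-5-ol
Product: 15 (2S,4S)-2-(2-isopropoxy-6-methoxyphenyl)-5,6,7,8-tetramethoxy-4-(triisopropylsilyloxy)chromane
Conditions: MeI, K2CO3, DMF, 0 °C to rt
Reagents that add atoms: iodomethane, CI
Why: Williamson methylation caps the only free phenol (C5–OH) so that the electron-rich ring survives the later oxidation, and the mild base at low temperature should not expel the neighbouring benzylic silyloxy group.

Step 8
Reactants: 15 (2S,4S)-2-(2-isopropoxy-6-methoxyphenyl)-5,6,7,8-tetramethoxy-4-(triisopropylsilyloxy)chromane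
Product: 16 (2S,4S)-2-(2-isopropoxy-6-methoxyphenyl)-5,6,7,8-tetramethoxychroman-4-ol
Conditions: Bu4NF, THF, 0 °C to rt
Reagents that add atoms: none
Why: Fluoride-mediated desilylation, driven by the strong Si–F bond, frees the C4 alcohol without touching the aryl ethers or either stereocentre.

Step 9
Reactants: 16 (2S,4S)-2-(2-isopropoxy-6-methoxyphenyl)-5,6,7,8-tetramethoxychroman-4-ol
Product: 17 (S)-2-(2-isopropoxy-6-methoxyphenyl)-5,6,7,8-tetramethoxychroman-4-one
Conditions: Dess–Martin periodinane, pyridine, CH2Cl2, 0 °C to rt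
Reagents that add atoms: none
Why: Dess–Martin oxidation converts the secondary benzylic alcohol into the aryl ketone under pyridine-buffered, near-neutral conditions that should neither ionise C4 nor open the pyranone ring, so C2 keeps its configuration.

Step 10
Reactants: 17 (S)-2-(2-isopropoxy-6-methoxyphenyl)-5,6,7,8-tetramethoxychroman-4-one
Product: 18 (S)-5-hydroxy-2-(2-hydroxy-6-methoxyphenyl)-6,7,8-trimethoxychroman-4-one
Conditions: BCl3, CH2Cl2, −78 to 0 °C; then pH 7 buffer
Reagents that add atoms: none
Why: BCl3 dealkylation removes the secondary isopropyl group from the ring B ether and, through a six-membered boron chelate between the C4 carbonyl and O5, the peri methyl group alone among the methoxy groups, while the low temperature should prevent ionisation of the benzylic C2–O1 bond.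

Compound list
1 | 2-hydroxy-6-methoxybenzaldehyde | COc1cccc(O)c1C=O | starting material
2 | 2-isopropoxy-6-methoxybenzaldehyde | CC(C)Oc1cccc(OC)c1C=O | intermediate
3 | (E)-1-methoxy-3-(trimethylsilyloxy)buta-1,3-diene | CO/C=C/C(=C)O[Si](C)(C)C | starting material
4 | (S,E)-5-(2-isopropoxy-6-methoxyphenyl)-1-methoxy-5-(trimethylsilyloxy)pent-1-en-3-one (silylated aldol adduct, not isolated) | CC(C)Oc1cccc(OC)c1[C@H](CC(=O)/C=C/OC)O[Si](C)(C)C | intermediate
5 | (S)-2-(2-isopropoxy-6-methoxyphenyl)-2,3-dihydro-4H-pyran-4-one | CC(C)Oc1cccc(OC)c1[C@@H]1CC(=O)C=CO1 | intermediate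
6 | (2S,4S)-2-(2-isopropoxy-6-methoxyphenyl)-3,4-dihydro-2H-pyran-4-ol (2,4-cis) | CC(C)Oc1cccc(OC)c1[C@@H]1C[C@H](O)C=CO1 | intermediate
7 | (2S,4S)-2-(2-isopropoxy-6-methoxyphenyl)-4-(triisopropylsilyloxy)-3,4-dihydro-2H-pyran | CC(C)Oc1cccc(OC)c1[C@@H]1C[C@H](O[Si](C(C)C)(C(C)C)C(C)C)C=CO1 | intermediate
8 | dimethyl squarate (3,4-dimethoxycyclobut-3-ene-1,2-dione) | COC1=C(OC)C(=O)C1=O | starting material
9 | 6-lithio derivative of 7 (C6-lithiated dihydropyran, not isolated) | CC(C)Oc1cccc(OC)c1[C@@H]1C[C@H](O[Si](C(C)C)(C(C)C)C(C)C)C=C([Li])O1 | intermediate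
10 | lithium alkoxide of the squarate adduct (lithium 1-(dihydropyran-6-yl)-2,3-dimethoxy-4-oxocyclobut-2-en-1-olate, both epimers, not isolated) | CC(C)Oc1cccc(OC)c1[C@@H]1C[C@H](O[Si](C(C)C)(C(C)C)C(C)C)C=C(O1)C1(O[Li])C(=O)C(OC)=C1OC | intermediate
11 | 4-[(2S,4S)-2-(2-isopropoxy-6-methoxyphenyl)-4-(triisopropylsilyloxy)-3,4-dihydro-2H-pyran-6-yl]-2,3,4-trimethoxycyclobut-2-en-1-one (both epimers at cyclobutenone C4) | CC(C)Oc1cccc(OC)c1[C@@H]1C[C@H](O[Si](C(C)C)(C(C)C)C(C)C)C=C(O1)C1(OC)C(=O)C(OC)=C1OC | intermediate
12 | dienylketene: 2,3,4-trimethoxy-4-(dihydropyran-6-yl)buta-1,3-dien-1-one, dihydropyranyl group cis to the ketene-bearing carbon (not isolated) | CC(C)Oc1cccc(OC)c1[C@@H]1C[C@H](O[Si](C(C)C)(C(C)C)C(C)C)C=C(O1)/C(OC)=C(OC)\C(OC)=C=O | intermediate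
13 | cyclohexadienone: (2S,4S)-2-aryl-6,7,8-trimethoxy-4-(triisopropylsilyloxy)-2,3,4,4a-tetrahydro-5H-chromen-5-one, either configuration at C4a (not isolated) | CC(C)Oc1cccc(OC)c1[C@@H]1C[C@H](O[Si](C(C)C)(C(C)C)C(C)C)C2C(=O)C(OC)=C(OC)C(OC)=C2O1 | intermediate
14 | (2S,4S)-2-(2-isopropoxy-6-methoxyphenyl)-6,7,8-trimethoxy-4-(triisopropylsilyloxy)chroman-5-ol | CC(C)Oc1cccc(OC)c1[C@@H]1C[C@H](O[Si](C(C)C)(C(C)C)C(C)C)c2c(O)c(OC)c(OC)c(OC)c2O1 | intermediate
15 | (2S,4S)-2-(2-isopropoxy-6-methoxyphenyl)-5,6,7,8-tetramethoxy-4-(triisopropylsilyloxy)chromane | CC(C)Oc1cccc(OC)c1[C@@H]1C[C@H](O[Si](C(C)C)(C(C)C)C(C)C)c2c(OC)c(OC)c(OC)c(OC)c2O1 | intermediate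
16 | (2S,4S)-2-(2-isopropoxy-6-methoxyphenyl)-5,6,7,8-tetramethoxychroman-4-ol | CC(C)Oc1cccc(OC)c1[C@@H]1C[C@H](O)c2c(OC)c(OC)c(OC)c(OC)c2O1 | intermediate
17 | (S)-2-(2-isopropoxy-6-methoxyphenyl)-5,6,7,8-tetramethoxychroman-4-one | CC(C)Oc1cccc(OC)c1[C@@H]1CC(=O)c2c(OC)c(OC)c(OC)c(OC)c2O1 | intermediate
18 | (S)-5-hydroxy-2-(2-hydroxy-6-methoxyphenyl)-6,7,8-trimethoxychroman-4-one | COc1cccc(O)c1[C@@H]1CC(=O)c2c(O)c(OC)c(OC)c(OC)c2O1 | target

Total step count: 10. Longest linear sequence: 10 steps (1 to 18).

Steps most likely to fail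

Risk at step 6 (ring expansion). At the temperature needed for ring opening the dienylketene may be consumed by intermolecular reactions before it cyclises. The very electron-rich product may also lose its benzylic C4 silyloxy group through quinone methide formation. The fallback gives up the ring expansion and builds the flavanone on a preformed ring A. It sets out from aldehyde 2. Claisen–Schmidt condensation with 1-(2-hydroxy-3,4,5,6-tetramethoxyphenyl)ethanone (CC(=O)c1c(O)c(OC)c(OC)c(OC)c1OC; KOH, EtOH, rt) should give (E)-1-(2-hydroxy-3,4,5,6-tetramethoxyphenyl)-3-(2-isopropoxy-6-methoxyphenyl)prop-2-en-1-one F1. Enantioselective intramolecular oxa-Michael addition of F1 follows, catalysed by a cinchona-alkaloid-derived bifunctional thiourea (the pseudoenantiomer that favours the S product). The enantiomeric purity is raised by crystallisation or by chromatography on a chiral phase if required. The fallback comes back to the route at flavanone 17, at the cost of less dependable enantiocontrol.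

Risk at step 5 (lithiation, addition, O-methylation). Deprotonation may not be selective for C6, with competition from the benzylic C2–H and from the positions ortho to the ring B ethers, and the vinyllithium may be lost before it reaches the squarate. The fallback places the anion with a sulfone instead of relying on kinetic C–H acidity. It sets out from 7. Addition of benzenesulfinic acid across the enol ether (CH2Cl2, rt) should give (2S,4S)-2-(2-isopropoxy-6-methoxyphenyl)-6-(phenylsulfonyl)-4-(triisopropylsilyloxy)tetrahydro-2H-pyran F2 as a mixture at C6. Deprotonation with LiN(iPr)2 (THF, −78 °C) gives the sulfone-stabilised α-alkoxy carbanion, which forms far more readily than any aryl or benzylic anion. Addition to dimethyl squarate 8 and O-methylation with MeOTf then give the 6-(phenylsulfonyl)tetrahydropyranyl analogue of 11 F3. Loss of benzenesulfinic acid from F3 (on warming, or with DBU) restores the C5=C6 enol ether, and the fallback comes back to the route at 11.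

Risk at step 2 (asymmetric cycloaddition). Facial selectivity may be poor with the doubly ortho-substituted, electron-rich aldehyde. Enantiomeric purity may also erode through acid-promoted ionisation at the benzylic carbon during ring closure. The fallback replaces asymmetric catalysis by resolution. It sets out from 2 and 3. ZnCl2-promoted cycloaddition (THF, rt; then dilute CF3CO2H) should give racemic 2-(2-isopropoxy-6-methoxyphenyl)-2,3-dihydro-4H-pyran-4-one F4. Luche reduction (NaBH4, CeCl3·7H2O, MeOH, −78 °C) gives the racemic cis alcohol F5. Steglich esterification with (S)-2-methoxy-2-phenylacetic acid (DCC, DMAP, CH2Cl2) gives two diastereomeric esters, separated by chromatography or crystallisation. These are the (2S,4S)-dihydropyranyl (S)-2-methoxy-2-phenylacetate F6 and the (2R,4R)-dihydropyranyl (S)-2-methoxy-2-phenylacetate F7. Saponification of F6 (LiOH, THF–H2O, 0 °C) comes back to the route at alcohol 6.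

Further compounds
F1 | step 6 | (E)-1-(2-hydroxy-3,4,5,6-tetramethoxyphenyl)-3-(2-isopropoxy-6-methoxyphenyl)prop-2-en-1-one | CC(C)Oc1cccc(OC)c1/C=C/C(=O)c1c(O)c(OC)c(OC)c(OC)c1OC
F2 | step 5 | (2S,4S)-2-(2-isopropoxy-6-methoxyphenyl)-6-(phenylsulfonyl)-4-(triisopropylsilyloxy)tetrahydro-2H-pyran (mixture at C6) | CC(C)Oc1cccc(OC)c1[C@@H]1C[C@H](O[Si](C(C)C)(C(C)C)C(C)C)CC(O1)S(=O)(=O)c1ccccc1
F3 | step 5 | 2,3,4-trimethoxy-4-[6-(2-isopropoxy-6-methoxyphenyl)-2-(phenylsulfonyl)-4-(triisopropylsilyloxy)tetrahydro-2H-pyran-2-yl]cyclobut-2-en-1-one (aryl and silyloxy carbons as in 7, mixture at the two new centres) | CC(C)Oc1cccc(OC)c1[C@@H]1C[C@H](O[Si](C(C)C)(C(C)C)C(C)C)CC(O1)(S(=O)(=O)c1ccccc1)C1(OC)C(=O)C(OC)=C1OC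
F4 | step 2 | racemic 2-(2-isopropoxy-6-methoxyphenyl)-2,3-dihydro-4H-pyran-4-one | CC(C)Oc1cccc(OC)c1C1CC(=O)C=CO1
F5 | step 2 | racemic cis-2-(2-isopropoxy-6-methoxyphenyl)-3,4-dihydro-2H-pyran-4-ol (both enantiomers shown) | CC(C)Oc1cccc(OC)c1[C@@H]1C[C@H](O)C=CO1.CC(C)Oc1cccc(OC)c1[C@H]1C[C@@H](O)C=CO1
F6 | step 2 | (2S,4S)-2-(2-isopropoxy-6-methoxyphenyl)-3,4-dihydro-2H-pyran-4-yl (S)-2-methoxy-2-phenylacetate | CC(C)Oc1cccc(OC)c1[C@@H]1C[C@H](OC(=O)[C@@H](OC)c2ccccc2)C=CO1
F7 | step 2 | (2R,4R)-2-(2-isopropoxy-6-methoxyphenyl)-3,4-dihydro-2H-pyran-4-yl (S)-2-methoxy-2-phenylacetate | CC(C)Oc1cccc(OC)c1[C@H]1C[C@@H](OC(=O)[C@@H](OC)c2ccccc2)C=CO1
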